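Ring A = C1–C5 and C10 (acetate ring); ring B = C5–C10 (enedione ring); acetyl = C11/C12. Locants are eremophilane locants, and β is the face of the C5 methyl group.
Cuts, in order: C9–O (angelate, back to a 9β,10β-epoxide); C7–C11 and the C6=C7 unsaturation; C9–C10 together with the oxirane O–C9 bond (Darzens); C5–C6 (Michael).
Enabling feature: in ring B the trans C9-acyloxy/C10-hydroxy pair lies next to the C8 ketone. It is therefore an α,β-epoxy ketone opened at Cα, and its Cβ (C10) is a ring A carbonyl carbon 1,5-related to C8 through C5–C6–C7.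
Forward: ring A comes from 2,3-dimethylphenol, which already carries both methyl groups and the C10 oxygen; the C3 oxygen enters in step 1. The chain C6–C9 is joined at C5. Ring B and a temporary oxirane then close in one operation. The oxirane shields C9/C10 while C7 is acetylated and C6=C7 is introduced, and angelic acid opens it last.
Stereochemistry: C3 comes from a CBS reduction, the only reagent control. C4 is set by hydride delivery anti to the C3 acetate and C5 by attack anti to the C4 methyl. C10 and C9 are set in the key step, and C9 is then inverted by SN2. The (Z)-alkene arrives with angelic acid.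

Key step: step 8

Assumption: the 2-methylbut-2-enoate in the target SMILES is the (Z)-isomer (angelate), so commercial angelic acid serves as the ester source.

Step 1
Reactants: 1 2,3-dimethylphenol
Product: 3 4,4-dimethoxy-2,3-dimethylcyclohexa-2,5-dien-1-one, via 4-methoxy-2,3-dimethylphenol 2 (not isolated)
Conditions: PhI(OAc)2 (2.2 equiv), MeOH, 0 °C to rt
Reagents that add atoms: methanol, CO
Why: Twofold oxidative dearomatisation of a phenol with PhI(OAc)2 in methanol should first methoxylate the free para position and then trap the more electron-rich 4-methoxyphenol as the p-quinone monoketal; no stereocentre is formed.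

Step 2
Reactants: 3 4,4-dimethoxy-2,3-dimethylcyclohexa-2,5-dien-1-one
Product: 4 4,4-dimethoxy-2,3-dimethylcyclohex-2-en-1-one
Conditions: H2 (1 atm), RhCl(PPh3)3 (5 mol %), toluene/EtOH, rt
Reagents that add atoms: none
Why: Chemoselective homogeneous hydrogenation distinguishes alkenes by substitution, so the disubstituted C=C of the cross-conjugated dienone should be saturated while the tetrasubstituted C=C and the ketal remain.

Step 3
Reactants: 4 4,4-dimethoxy-2,3-dimethylcyclohex-2-en-1-one
Product: 5 (1S)-4,4-dimethoxy-2,3-dimethylcyclohex-2-en-1-ol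
Conditions: (R)-2-methyl-CBS-oxazaborolidine (10 mol %), BH3·SMe2, THF, −20 °C; MeOH, then pH 7 buffer
Reagents that add atoms: none
Why: In this Corey–Bakshi–Shibata reduction the α-methylated alkene arm acts as the large group and the CH2 arm as the small one, so the (R)-catalyst should give the (S)-allylic alcohol, which is the future C3.

Step 4
Reactants: 5 (1S)-4,4-dimethoxy-2,3-dimethylcyclohex-2-en-1-ol
Product: 7 (1S)-2,3-dimethyl-4-oxocyclohex-2-en-1-yl acetate, via ketal acetate 6 (not isolated)
Conditions: Ac2O, pyridine, DMAP (cat.), CH2Cl2, 0 °C to rt; then aq. oxalic acid, THF, rt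
Reagents that add atoms: acetic anhydride, CC(=O)OC(C)=O; water, O
Why: O-Acetylation followed by mild hydrolysis of the allylic dimethyl ketal is standard protecting-group chemistry; it transposes the enone (the ketal carbon becomes C10=O) and does not touch the C3 stereocentre.

Step 5
Reactants: 7 (1S)-2,3-dimethyl-4-oxocyclohex-2-en-1-yl acetate
Product: 8 (1S,2R)-2,3-dimethyl-4-[(triethylsilyl)oxy]cyclohex-3-en-1-yl acetate
Conditions: Et3SiH (1.5 equiv), RhCl(PPh3)3 (2 mol %), toluene, 60 °C
Reagents that add atoms: triethylsilane, CC[SiH](CC)CC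
Why: Rhodium-catalysed 1,4-hydrosilylation of an enone with a monohydrosilane gives the regiodefined tetrasubstituted silyl enol ether, and because A(1,2) strain with the C4 methyl holds the C3 acetate pseudoaxial, hydride should reach C4 from the opposite (α) face and leave the C4 methyl cis to the acetate.

Step 6
Reactants: 9 2-chloro-N-methoxy-N-methylacetamide
Product: 10 1-chlorobut-3-en-2-one
Conditions: CH2=CHMgBr (1.05 equiv), THF, −78 °C; inverse quench into cold 1 M HCl; used freshly prepared
Reagents that add atoms: vinylmagnesium bromide, C=C[Mg]Br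
Why: In this Weinreb ketone synthesis the chelated tetrahedral adduct stops the Grignard addition at the ketone stage, and the acidic inverse quench keeps the released amine from adding to the vinyl ketone.

Step 7
Reactants: 8 (1S,2R)-2,3-dimethyl-4-[(triethylsilyl)oxy]cyclohex-3-en-1-yl acetate; 10 1-chlorobut-3-en-2-one
Product: 12 (1S,2R,3R)-3-(4-chloro-3-oxobutyl)-2,3-dimethyl-4-oxocyclohexyl acetate, via side-chain triethylsilyl enol ether 11 (not isolated)
Conditions: HNTf2 (5 mol %), CH2Cl2, −78 °C; then 1 M HCl, THF, 0 °C
Reagents that add atoms: none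
Why: In this Mukaiyama–Michael addition under silyl-transfer catalysis the C4 methyl is pseudoaxial (A(1,2) strain with the C5 methyl), so the vinyl ketone should be attacked from the α face of C5 along the chair-like axial trajectory, setting the quaternary C5 with the two methyl groups cis.

Step 8
Reactants: 12 (1S,2R,3R)-3-(4-chloro-3-oxobutyl)-2,3-dimethyl-4-oxocyclohexyl acetate
Product: 14 (3S,4R,5R,9R,10R)-3β-acetoxy-9β,10β-epoxy-11,12,13-trinoreremophilan-8-one, via potassium 9α-chloro aldolate 13 (not isolated)
Conditions: KN(SiMe3)2 (1.05 equiv), THF, −78 °C to 0 °C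
Reagents that add atoms: none
Why: KN(SiMe3)2 removes the most acidic proton, on the chlorine-bearing C9, the chloro enolate adds to the ring A ketone C10, and the aldolate oxygen then displaces chloride; this is an intramolecular Darzens condensation of an α-chloro ketone, that is, a Robinson-type ketol closure intercepted at the epoxide oxidation level. Ring B closes by a 6-(enolendo)-exo-trig aldol addition (C9–C10), and the temporary oxirane closes by a 3-exo-tet substitution (O–C9). C10 is controlled by ring A: in the chair with the C3 acetate equatorial, the C5 side chain is axial on the α face and can reach only the α face of the neighbouring carbonyl, so the fusion should be cis with the oxygen β, cis to the C5 methyl, whereas the chair needed for trans fusion carries a syn-diaxial acetate/methyl pair. C9 is controlled by the displacement itself: only the aldolate with chlorine anti-periplanar to the C10 oxygen (9α-Cl) can close, the other epimer returns by retro-aldol or enolisation, and so the reversible addition is drained into the single 9β,10β-epoxide. The step needs site selectivity among three enolisable positions (C9, C7, C1); the inductive effect of chlorine secures C9, and full conversion to this enolate masks the C8 carbonyl, which should shut off the bridged aldol from C1 and the Favorskii path from C7.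

Step 9
Reactants: 14 (3S,4R,5R,9R,10R)-3β-acetoxy-9β,10β-epoxy-11,12,13-trinoreremophilan-8-one
Product: 15 3β-acetoxy-9β,10β-epoxy-13-noreremophilane-8,11-dione (drawn as its C8 enol)
Conditions: LiN(SiMe3)2 (2.1 equiv), THF, −78 °C; 1-acetyl-1H-benzotriazole, −78 to 0 °C; aq. NH4Cl
Reagents that add atoms: 1-acetyl-1H-benzotriazole, CC(=O)n1nnc2ccccc21
Why: In this Claisen-type C-acylation of a lithium enolate with an N-acylbenzotriazole, C7 is the only enolisable position of the epoxy ketone (C9 is an oxirane carbon), and the second equivalent of base takes up the acidic β-diketone; the new C7 centre is lost to enolisation.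

Step 10
Reactants: 15 3β-acetoxy-9β,10β-epoxy-13-noreremophilane-8,11-dione
Product: 16 (3S,4R,5R,9R,10R)-3β-acetoxy-9β,10β-epoxy-13-noreremophil-6-ene-8,11-dione
Conditions: DDQ (1.1 equiv), 1,4-dioxane, rt
Reagents that add atoms: none
Why: DDQ dehydrogenation of an enolised β-dicarbonyl compound proceeds by hydride abstraction from C6 of the enol, and the quaternary C5 blocks any further tautomerisation of the 2-acyl enone; the epoxide and the acetate are inert to DDQ.

Step 11
Reactants: 16 (3S,4R,5R,9R,10R)-3β-acetoxy-9β,10β-epoxy-13-noreremophil-6-ene-8,11-dione; 17 angelic acid, (Z)-2-methylbut-2-enoic acid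
Product: 18 (3S,4R,5R,9S,10R)-3β-acetoxy-9α-angeloyloxy-10β-hydroxy-13-noreremophil-6-ene-8,11-dione (target)
Conditions: 17 (3 equiv), Cs2CO3 (0.3 equiv), DMF, 45 °C
Reagents that add atoms: none
Why: SN2 opening of an α,β-epoxy ketone by a carboxylate at the carbonyl-activated secondary Cα (trans-diaxial, Fürst–Plattner) inverts C9 to 9α-O and leaves the C10–O bond as the 10β-hydroxyl, while the acid buffer disfavours retro-aldol and dehydration; because angelic acid reacts as the nucleophile and is never activated at its carbonyl, its (Z)-geometry should be retained.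

Compound list
1 | 2,3-dimethylphenol | Cc1cccc(O)c1C | starting material
2 | 4-methoxy-2,3-dimethylphenol | COc1ccc(O)c(C)c1C | intermediate
3 | 4,4-dimethoxy-2,3-dimethylcyclohexa-2,5-dien-1-one | COC1(OC)C=CC(=O)C(C)=C1C | intermediate
4 | 4,4-dimethoxy-2,3-dimethylcyclohex-2-en-1-one | COC1(OC)CCC(=O)C(C)=C1C | intermediate
5 | (1S)-4,4-dimethoxy-2,3-dimethylcyclohex-2-en-1-ol | O[C@H]1CCC(OC)(OC)C(C)=C1C | intermediate
6 | (1S)-4,4-dimethoxy-2,3-dimethylcyclohex-2-en-1-yl acetate | CC(=O)O[C@H]1CCC(OC)(OC)C(C)=C1C | intermediate
7 | (1S)-2,3-dimethyl-4-oxocyclohex-2-en-1-yl acetate | CC(=O)O[C@H]1CCC(=O)C(C)=C1C | intermediate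
8 | (1S,2R)-2,3-dimethyl-4-[(triethylsilyl)oxy]cyclohex-3-en-1-yl acetate | CC(=O)O[C@H]1CCC(O[Si](CC)(CC)CC)=C(C)[C@H]1C | intermediate
9 | 2-chloro-N-methoxy-N-methylacetamide | CON(C)C(=O)CCl | starting material
10 | 1-chlorobut-3-en-2-one | C=CC(=O)CCl | intermediate
11 | (1S,2R,3R)-3-[(Z)-4-chloro-3-(triethylsilyloxy)but-2-enyl]-2,3-dimethyl-4-oxocyclohexyl acetate | CC(=O)O[C@H]1CCC(=O)[C@](C)(C/C=C(\O[Si](CC)(CC)CC)CCl)[C@H]1C | intermediate
12 | (1S,2R,3R)-3-(4-chloro-3-oxobutyl)-2,3-dimethyl-4-oxocyclohexyl acetate | CC(=O)O[C@H]1CCC(=O)[C@](C)(CCC(=O)CCl)[C@H]1C | intermediate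
13 | potassium alkoxide of 3β-acetoxy-9α-chloro-10β-hydroxy-11,12,13-trinoreremophilan-8-one (cis-fused) | CC(=O)O[C@H]1CC[C@]2([O-])[C@H](Cl)C(=O)CC[C@]2(C)[C@H]1C.[K+] | intermediate
14 | (3S,4R,5R,9R,10R)-3β-acetoxy-9β,10β-epoxy-11,12,13-trinoreremophilan-8-one | CC(=O)O[C@H]1CC[C@]23O[C@H]2C(=O)CC[C@]3(C)[C@H]1C | intermediate
15 | 3β-acetoxy-9β,10β-epoxy-13-noreremophilane-8,11-dione, C8 enol form | CC(=O)O[C@H]1CC[C@]23O[C@H]2C(O)=C(C(C)=O)C[C@]3(C)[C@H]1C | intermediate
16 | (3S,4R,5R,9R,10R)-3β-acetoxy-9β,10β-epoxy-13-noreremophil-6-ene-8,11-dione | CC(=O)O[C@H]1CC[C@]23O[C@H]2C(=O)C(C(C)=O)=C[C@]3(C)[C@H]1C | intermediate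
17 | angelic acid, (Z)-2-methylbut-2-enoic acid | C/C=C(/C)C(=O)O | starting material
18 | (3S,4R,5R,9S,10R)-3β-acetoxy-9α-angeloyloxy-10β-hydroxy-13-noreremophil-6-ene-8,11-dione | C/C=C(/C)C(=O)O[C@@H]1C(=O)C(C(C)=O)=C[C@]2(C)[C@@H](C)[C@@H](OC(C)=O)CC[C@]12O | target

Total step count: 11. Longest linear sequence: 10 steps (steps 1–5 and 7–11).

Steps most likely to fail

1. Step 8.
- Risk: attack on the hindered C10 carbonyl may be outrun by proton shuffling to the C1 or C7 enolate. That would lead to bridged aldolisation onto C8, Favorskii-type contraction or retro-Michael cleavage.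
- Fallback (Robinson annulation followed by Weitz–Scheffer epoxidation): it sets out from 8. Addition of 8 to but-3-en-2-one under the conditions of step 7 should give (1S,2R,3R)-2,3-dimethyl-4-oxo-3-(3-oxobutyl)cyclohexyl acetate F1. Aldol condensation (pyrrolidine, AcOH, toluene, reflux) should give (1R,2S,8aR)-1,8a-dimethyl-6-oxo-1,2,3,4,6,7,8,8a-octahydronaphthalen-2-yl acetate F2. Nucleophilic epoxidation (t-BuOOH, DBU, CH2Cl2) is expected on the β face, as for related angular-methyl octalones. The route is rejoined at 14.

2. Step 11.
- Risk: substitution at C9, next to a fully substituted carbon, may be slow. Loss of water from the product to the enol ester, or ionisation at C10, may then compete.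
- Fallback (the ester bond is made from the acyl side instead): it sets out from 16. Acid-catalysed hydrolysis (HClO4 cat., THF/H2O, 0 °C) by trans-diaxial opening at C9 should give 3β-acetoxy-9α,10β-dihydroxy-13-noreremophil-6-ene-8,11-dione F3. Separately, 17 with 2,4,6-trichlorobenzoyl chloride and Et3N should give angelic 2,4,6-trichlorobenzoic anhydride F4. Heating F3 with F4 in toluene at 80 °C without a nucleophilic catalyst should acylate only the secondary C9 hydroxyl and keep the (Z)-geometry. The route is rejoined at 18.

3. Step 5.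
- Risk: hydrometalation of the tetrasubstituted alkene may be sluggish. The rhodium catalyst may ionise the allylic acetate. 1,2-Addition or poor facial selectivity is also possible.
- Fallback (reduction and enol ether formation are separated): it sets out from 7. Heterogeneous hydrogenation (H2, Rh/Al2O3, EtOAc) from the face anti to the acetate should give (1S,2R,3S)-2,3-dimethyl-4-oxocyclohexyl acetate F5. Silylation under equilibrating conditions (Et3SiCl, NaI, Et3N, MeCN) should favour the more substituted enol ether. The route is rejoined at 8.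

Further compounds
F1 | step 8 | (1S,2R,3R)-2,3-dimethyl-4-oxo-3-(3-oxobutyl)cyclohexyl acetate | CC(=O)O[C@H]1CCC(=O)[C@](C)(CCC(C)=O)[C@H]1C
F2 | step 8 | (1R,2S,8aR)-1,8a-dimethyl-6-oxo-1,2,3,4,6,7,8,8a-octahydronaphthalen-2-yl acetate | CC(=O)O[C@H]1CCC2=CC(=O)CC[C@]2(C)[C@H]1C
F3 | step 11 | 3β-acetoxy-9α,10β-dihydroxy-13-noreremophil-6-ene-8,11-dione | O[C@@H]1C(=O)C(C(C)=O)=C[C@]2(C)[C@@H](C)[C@@H](OC(C)=O)CC[C@]12O
F4 | step 11 | angelic 2,4,6-trichlorobenzoic anhydride | C/C=C(/C)C(=O)OC(=O)c1c(Cl)cc(Cl)cc1Cl
F5 | step 5 | (1S,2R,3S)-2,3-dimethyl-4-oxocyclohexyl acetate | CC(=O)O[C@H]1CCC(=O)[C@@H](C)[C@H]1C
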